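**Retrosynthetic overview**
1. Target 16 ⇐ 6β,7β-diol lactone 15 by oxidation of the allylic C-7 alcohol; 15 ⇐ ene-dione 13 by one hydride reduction that sets C-6 from the α face and converts the dioxolanone into the butyrolactone.
2. 13 ⇐ enone 11 by α′-oxygenation at C-6.
3. Key disconnection C-12–C-13: the enolate of the (R)-malic acid/pivalaldehyde dioxolanone 10 (C-13 used as an α-oxy carbanion) adds 1,6 to the δ-carbon of 9-vinyl enone 7, joining two acceptor-type carbons and setting C-13.
4. 7 ⇐ (+)-sclareolide 1 by lactone opening/dehydration, reduction, acetylation, allylic oxidation and elimination.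
5. Ring order: rings A and B (C-5, C-10) come intact from sclareolide; the temporary dioxolanone ring is made in step 6; the butyrolactone ring closes in step 10.

Assumption: labdane numbering is used in names (β = face of the C-10 methyl), and (R)-malic acid is taken as a commercial chiral-pool reagent.

**Route**

Step 1
Reactants: 1 (+)-sclareolide
Product: 3 methyl (5S,10S)-13,14,15,16-tetranorlabd-8-en-12-oate, via unsaturated acid 2 (not isolated)
Conditions: conc. H2SO4, MeOH, reflux; AgNO3–SiO2 chromatography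
Reagents that add atoms: methanol, SMILES CO
Why: Acid-catalysed alkyl–oxygen (E1) cleavage of the tertiary lactone with equilibration gives the tetrasubstituted 8(9)-alkene acid, expected as the main isomer, which is trapped by Fischer esterification; C-5 and C-10 are carried over unchanged from sclareolide.

Step 2
Reactants: 3 methyl (5S,10S)-13,14,15,16-tetranorlabd-8-en-12-oate
Product: 4 (5S,10S)-13,14,15,16-tetranorlabd-8-en-12-ol
Conditions: LiAlH4, THF, 0 °C → rt
Reagents that add atoms: none
Why: LiAlH4 ester reduction gives the primary alcohol without touching the alkene or any stereocentre.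

Step 3
Reactants: 4 (5S,10S)-13,14,15,16-tetranorlabd-8-en-12-ol
Product: 5 (5S,10S)-13,14,15,16-tetranorlabd-8-en-12-yl acetate
Conditions: Ac2O, pyridine, DMAP (cat.), CH2Cl2, rt
Reagents that add atoms: acetic anhydride, SMILES CC(=O)OC(C)=O
Why: Acetylation protects the alcohol for the chromium oxidation and installs the leaving group used in step 5.

Step 4
Reactants: 5 (5S,10S)-13,14,15,16-tetranorlabd-8-en-12-yl acetate
Product: 6 (5S,10S)-7-oxo-13,14,15,16-tetranorlabd-8-en-12-yl acetate
Conditions: CrO3, 3,5-dimethylpyrazole, CH2Cl2, −20 °C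
Reagents that add atoms: chromium trioxide CrO3, SMILES O=[Cr](=O)=O
Why: Allylic oxidation with the CrO3–3,5-dimethylpyrazole complex converts the ring allylic methylene C-7 into the conjugated 7-oxo-8-ene, the usual outcome for 8-ene labdanes and drimanes.

Step 5
Reactants: 6 (5S,10S)-7-oxo-13,14,15,16-tetranorlabd-8-en-12-yl acetate
Product: 7 (5S,10S)-13,14,15,16-tetranorlabda-8,11-dien-7-one
Conditions: DBU, toluene, 80 °C
Reagents that add atoms: none
Why: Vinylogous E1cB elimination (γ-deprotonation at C-11, loss of acetate from C-12) gives the conjugated 9-vinyl dienone.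

Step 6
Reactants: 8 (R)-malic acid; 9 pivalaldehyde
Product: 10 2-[(2R,4R)-2-tert-butyl-5-oxo-1,3-dioxolan-4-yl]acetic acid
Conditions: TsOH·H2O (cat.), H2SO4 (cat.), pentane, reflux (Dean–Stark); recrystallisation
Reagents that add atoms: none
Why: Seebach acetalisation of the α-hydroxy acid unit gives the thermodynamically preferred cis acetal (tert-butyl cis to the CH2CO2H arm), purified by crystallisation, with the malic acid stereocentre (future C-13) untouched.

Step 7
Reactants: 7 (5S,10S)-13,14,15,16-tetranorlabda-8,11-dien-7-one; 10 2-[(2R,4R)-2-tert-butyl-5-oxo-1,3-dioxolan-4-yl]acetic acid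
Product: 11 pivalaldehyde acetal-lactone of (13R)-13-hydroxy-7-oxolabd-8-ene-15,16-dioic acid (dioxolanone across 13-O and C-16, C-15 acid free)
Conditions: 10, LiHMDS (2.1 equiv), THF–DMPU, −78 °C; then 7, −78 → −40 °C; 1 M HCl
Reagents that add atoms: none
Why: Proposed new method: the lithium enolate of the dioxolanone turns the carbinol carbon C-13 (otherwise a ketone-type acceptor) into an α-oxy carbanion that adds in a vinylogous 1,6-Michael reaction to the unhindered δ-carbon C-12 of the dienone (the β-carbon C-9 is fully substituted), attack anti to the tert-butyl group replacing the former C–H with retention (self-regeneration of stereocentres) to fix 13R, and protonation returns the conjugated 8-en-7-one; the closest known reactions are Seebach's alkylations and Michael additions of 2-tert-butyl-1,3-dioxolan-4-one enolates.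

Step 8
Reactants: 11 pivalaldehyde acetal-lactone of (13R)-13-hydroxy-7-oxolabd-8-ene-15,16-dioic acid
Product: 12 pivalaldehyde acetal-lactone of (13R)-6α,13-dihydroxy-7-oxolabd-8-ene-15,16-dioic acid
Conditions: NaHMDS (2.2 equiv), THF, −78 °C; then 2-(phenylsulfonyl)-3-phenyloxaziridine; 1 M HCl
Reagents that add atoms: 2-(phenylsulfonyl)-3-phenyloxaziridine, SMILES O=S(=O)(c1ccccc1)N1OC1c1ccccc1
Why: Kinetic α′-enolisation at C-6 and Davis oxaziridine hydroxylation deliver oxygen from the open α face (6α-OH), which does not matter because C-6 becomes a ketone in step 9.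

Step 9
Reactants: 12 pivalaldehyde acetal-lactone of (13R)-6α,13-dihydroxy-7-oxolabd-8-ene-15,16-dioic acid
Product: 13 pivalaldehyde acetal-lactone of (13R)-13-hydroxy-6,7-dioxolabd-8-ene-15,16-dioic acid
Conditions: Dess–Martin periodinane, CH2Cl2, 0 °C, 20 min; used at once
Reagents that add atoms: none
Why: Dess–Martin oxidation of the α-ketol gives the 6,7-dione under non-basic conditions, so the trans ring fusion at C-5 should survive if the crude dione is reduced immediately.

Step 10
Reactants: 13 pivalaldehyde acetal-lactone of (13R)-13-hydroxy-6,7-dioxolabd-8-ene-15,16-dioic acid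
Product: 15 (13R)-6β,7β,13-trihydroxylabd-8-en-15,16-olide, via tetrahydroxy acid 14 (not isolated)
Conditions: LiBH4 (excess), THF, −78 → 0 °C; then 1 M HCl (pH 3), rt
Reagents that add atoms: none
Why: In this borohydride reduction hydride reaches C-6 and C-7 from the α face, opposite the axial C-4β and C-10 methyls, giving the axial 6β-alcohol as in 6-oxo drimanes and steroids, while the activated dioxolanone is reduced to the C-16 primary alcohol with loss of the acetal, the lithium carboxylate is left alone at this temperature, and acidification closes the γ-lactone (lactonisation).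

Step 11
Reactants: 15 (13R)-6β,7β,13-trihydroxylabd-8-en-15,16-olide
Product: 16 (13R)-6β,13-dihydroxy-7-oxolabd-8-en-15,16-olide (target, 5S,6S,10S,13R)
Conditions: MnO2, CH2Cl2, rt
Reagents that add atoms: none
Why: MnO2 oxidises only the allylic C-7 alcohol (chemoselective allylic oxidation), restoring the enone and leaving the 6β-secondary alcohol, the 13-tertiary alcohol, the lactone and all stereocentres untouched.

**Compound list**
1 | (+)-sclareolide (8α,12-lactone of 8α-hydroxy-13,14,15,16-tetranorlabdan-12-oic acid) | C[C@]1(OC(=O)C2)[C@H]2[C@@]3(C)CCCC(C)(C)[C@@H]3CC1 | starting material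
2 | (5S,10S)-13,14,15,16-tetranorlabd-8-en-12-oic acid (CH2CO2H on C-9, tetrasubstituted alkene) | CC1=C(CC(=O)O)[C@@]2(C)CCCC(C)(C)[C@@H]2CC1 | intermediate (not isolated)
3 | methyl (5S,10S)-13,14,15,16-tetranorlabd-8-en-12-oate | CC1=C(CC(=O)OC)[C@@]2(C)CCCC(C)(C)[C@@H]2CC1 | intermediate
4 | (5S,10S)-13,14,15,16-tetranorlabd-8-en-12-ol | CC1=C(CCO)[C@@]2(C)CCCC(C)(C)[C@@H]2CC1 | intermediate
5 | (5S,10S)-13,14,15,16-tetranorlabd-8-en-12-yl acetate | CC1=C(CCOC(C)=O)[C@@]2(C)CCCC(C)(C)[C@@H]2CC1 | intermediate
6 | (5S,10S)-7-oxo-13,14,15,16-tetranorlabd-8-en-12-yl acetate | CC1=C(CCOC(C)=O)[C@@]2(C)CCCC(C)(C)[C@@H]2CC1=O | intermediate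
7 | (5S,10S)-13,14,15,16-tetranorlabda-8,11-dien-7-one (9-vinyl enone) | CC1=C(C=C)[C@@]2(C)CCCC(C)(C)[C@@H]2CC1=O | intermediate
8 | (R)-malic acid (D-malic acid) | O[C@H](CC(=O)O)C(=O)O | starting material
9 | pivalaldehyde (2,2-dimethylpropanal) | CC(C)(C)C=O | starting material
10 | 2-[(2R,4R)-2-tert-butyl-5-oxo-1,3-dioxolan-4-yl]acetic acid (cis acetal) | OC(=O)C[C@H]1O[C@@H](C(C)(C)C)OC1=O | intermediate
11 | pivalaldehyde acetal-lactone of (13R)-13-hydroxy-7-oxolabd-8-ene-15,16-dioic acid; (2R,4R)-dioxolanone, tert-butyl cis to the CH2CO2H arm | CC1=C(CC[C@]3(CC(=O)O)O[C@@H](C(C)(C)C)OC3=O)[C@@]2(C)CCCC(C)(C)[C@@H]2CC1=O | intermediate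
12 | 6α-hydroxy derivative of 11 (6R) | CC1=C(CC[C@]3(CC(=O)O)O[C@@H](C(C)(C)C)OC3=O)[C@@]2(C)CCCC(C)(C)[C@@H]2[C@@H](O)C1=O | intermediate
13 | 6,7-dioxo derivative of 11 (trans-fused ene-dione) | CC1=C(CC[C@]3(CC(=O)O)O[C@@H](C(C)(C)C)OC3=O)[C@@]2(C)CCCC(C)(C)[C@@H]2C(=O)C1=O | intermediate
14 | (13R)-6β,7β,13,16-tetrahydroxylabd-8-en-15-oic acid | CC1=C(CC[C@](O)(CO)CC(=O)O)[C@@]2(C)CCCC(C)(C)[C@@H]2[C@H](O)[C@@H]1O | intermediate (not isolated)
15 | (13R)-6β,7β,13-trihydroxylabd-8-en-15,16-olide | CC1=C(CC[C@]3(O)COC(=O)C3)[C@@]2(C)CCCC(C)(C)[C@@H]2[C@H](O)[C@@H]1O | intermediate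
16 | (5S,6S,10S,13R)-6β,13-dihydroxy-7-oxolabd-8-en-15,16-olide | CC1=C(CC[C@]2(O)COC(=O)C2)[C@@]2(C)CCCC(C)(C)[C@@H]2[C@H](O)C1=O | target

**Step count**
Total steps: 11. Longest linear sequence: 10 (steps 1–5 and 7–11; step 6 is a one-step side branch).

**Three steps most likely to fail, with fallbacks**

Step 7. The dioxolanone dianion may act as a base towards the enolisable dienone, add 1,2, or decompose before the 1,6-addition occurs. The fallback forms the same bond by direct alkylation before ring B is oxidised. It sets out from alcohol 4, which I2, PPh3 and imidazole convert into (5S,10S)-12-iodo-13,14,15,16-tetranorlabd-8-ene F1. The dianion of 10 (LiHMDS, THF–DMPU, −78 → −30 °C) is alkylated by F1 anti to the tert-butyl group, with the same sense of induction, to give the pivalaldehyde acetal-lactone of (13R)-13-hydroxylabd-8-ene-15,16-dioic acid F2. Allylic oxidation of F2 with CrO3 and 3,5-dimethylpyrazole then comes back to the route at 11.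

Step 9. The trans-fused ene-dione 13 can enolise towards C-5 or epimerise there before it is reduced. The fallback avoids any 1,2-dione and sets out from 12. LiBH4 followed by acid gives (13R)-6α,7β,13-trihydroxylabd-8-en-15,16-olide F3. TBSCl and imidazole silylate the less hindered allylic 7-hydroxyl to give (13R)-7β-(tert-butyldimethylsilyloxy)-6α,13-dihydroxylabd-8-en-15,16-olide F4. Dess–Martin oxidation gives (13R)-7β-(tert-butyldimethylsilyloxy)-13-hydroxy-6-oxolabd-8-en-15,16-olide F5, a 6-ketone with no neighbouring carbonyl. NaBH4 attacks F5 from the α face to give (13R)-7β-(tert-butyldimethylsilyloxy)-6β,13-dihydroxylabd-8-en-15,16-olide F6. TBAF buffered with AcOH removes the silyl group and comes back to the route at 15.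

Step 1. The E1 dehydration can give 7-ene and 8(17)-ene isomers and can relactonise, so the tetrasubstituted alkene may be obtained only in moderate yield. The fallback places the double bond regiospecifically and sets out from 1. α,β-Dehydrogenation of the lactone (LDA, then N-tert-butylbenzenesulfinimidoyl chloride) gives 13,14,15,16-tetranorlabd-9(11)-en-12,8α-olide F7. SmI2 in THF–HMPA with MeOH cleaves the allylic C-8–O bond reductively, and α-protonation of the resulting dienolate leaves the double bond only at 8(9), giving acid 2, this time isolated. LiAlH4 reduction of 2 comes back to the route at 4.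

**Further compounds**
F1 | step 7 | (5S,10S)-12-iodo-13,14,15,16-tetranorlabd-8-ene | CC1=C(CCI)[C@@]2(C)CCCC(C)(C)[C@@H]2CC1
F2 | step 7 | pivalaldehyde acetal-lactone of (13R)-13-hydroxylabd-8-ene-15,16-dioic acid | CC1=C(CC[C@]3(CC(=O)O)O[C@@H](C(C)(C)C)OC3=O)[C@@]2(C)CCCC(C)(C)[C@@H]2CC1
F3 | step 9 | (13R)-6α,7β,13-trihydroxylabd-8-en-15,16-olide | CC1=C(CC[C@]3(O)COC(=O)C3)[C@@]2(C)CCCC(C)(C)[C@@H]2[C@@H](O)[C@@H]1O
F4 | step 9 | (13R)-7β-(tert-butyldimethylsilyloxy)-6α,13-dihydroxylabd-8-en-15,16-olide | CC1=C(CC[C@]3(O)COC(=O)C3)[C@@]2(C)CCCC(C)(C)[C@@H]2[C@@H](O)[C@@H]1O[Si](C)(C)C(C)(C)C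
F5 | step 9 | (13R)-7β-(tert-butyldimethylsilyloxy)-13-hydroxy-6-oxolabd-8-en-15,16-olide | CC1=C(CC[C@]3(O)COC(=O)C3)[C@@]2(C)CCCC(C)(C)[C@@H]2C(=O)[C@@H]1O[Si](C)(C)C(C)(C)C
F6 | step 9 | (13R)-7β-(tert-butyldimethylsilyloxy)-6β,13-dihydroxylabd-8-en-15,16-olide | CC1=C(CC[C@]3(O)COC(=O)C3)[C@@]2(C)CCCC(C)(C)[C@@H]2[C@H](O)[C@@H]1O[Si](C)(C)C(C)(C)C
F7 | step 1 | 13,14,15,16-tetranorlabd-9(11)-en-12,8α-olide | C[C@]12OC(=O)C=C1[C@@]1(C)CCCC(C)(C)[C@@H]1CC2
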